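Each of the three trans-2-aryl-2,3-dihydrobenzofurans is a ring-contracted flavanone. Central ring A (2S aryl at C2, oxygen at C6, carbon at C3 and C4) is (2S)-naringenin whose aryl carbon C4a has moved from C4 to C3. One oxidative 1,2-aryl shift forms C3–C3a, shrinks the pyranone and turns the carbonyl carbon into an ester, later replaced by ring C, while the former 5-oxygen, already a triflate at C4, receives ring B. The precursor is (2S)-naringenin as its 7-O-isopropyl, 4'-O-pivaloyl, 5-O-triflyl derivative, so that only the benzo ring can migrate. Rings B and C (2R,3R) use the same contraction on a synthetic (2R)-flavanone.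

Key step: step 4

Assumption: commercial natural (2S)-naringenin is taken as enantiopure (to be confirmed by chiral HPLC before use), and (S)-t-BuPyOx is taken to deliver the (2R)-flavanone by analogy with its sense of induction on cyclic enones, the antipodal ligand being used otherwise.

Steps 1–4 make the ring A unit, steps 5–14 the ring B acid and the ring C triflate, and steps 15–22 assemble and deprotect.

Step 1
Reactants: 1 (2S)-naringenin; 2 propan-2-ol
Product: 3 (2S)-5-hydroxy-2-(4-hydroxyphenyl)-7-isopropoxychroman-4-one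
Conditions: i-PrOH (1.1 equiv), PPh3, DIAD, THF, 0 °C to rt
Reagents that add atoms: 2 propan-2-ol, CC(C)O
Why: Mitsunobu etherification: the most acidic phenol (7-OH, para to the carbonyl) displaces the phosphonium-activated alcohol, the hydrogen-bonded 5-OH does not react, and because no free base is present the flavanone cannot open to the chalcone, so C2 stays S.

Step 2
Reactants: 3 (2S)-5-hydroxy-2-(4-hydroxyphenyl)-7-isopropoxychroman-4-one; 4 pivaloyl chloride
Product: 5 4-[(2S)-5-hydroxy-7-isopropoxy-4-oxochroman-2-yl]phenyl pivalate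
Conditions: PivCl (1.1 equiv), pyridine, CH2Cl2, 0 °C
Reagents that add atoms: 4 pivaloyl chloride, CC(C)(C)C(=O)Cl
Why: Phenol O-acylation of the only non-chelated hydroxyl; pyridine is too weak to trigger ring opening, and the pivalate turns the 2-aryl group into a poor migrating and poor cation-stabilising group for step 4 while serving as a base-removable protecting group to the end.

Step 3
Reactants: 5 4-[(2S)-5-hydroxy-7-isopropoxy-4-oxochroman-2-yl]phenyl pivalate; 6 trifluoromethanesulfonic anhydride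
Product: 7 4-[(2S)-7-isopropoxy-4-oxo-5-(triflyloxy)chroman-2-yl]phenyl pivalate, i.e. (2S)-7-O-isopropyl-4'-O-pivaloyl-5-O-triflylnaringenin
Conditions: Tf2O, pyridine, CH2Cl2, −20 to 0 °C
Reagents that add atoms: 6 trifluoromethanesulfonic anhydride, O=S(=O)(OS(=O)(=O)C(F)(F)F)C(F)(F)F
Why: O-Triflation of the chelated 5-hydroxyl, which resists alkylation without strong base but reacts readily with Tf2O/pyridine; the triflate is inert to acid and oxidant, tempers the arene against electrophilic iodine and is already the cross-coupling handle needed at C4 of ring A.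

Step 4
Reactants: 7 (2S)-7-O-isopropyl-4'-O-pivaloyl-5-O-triflylnaringenin; 8 trimethyl orthoformate; 9 (diacetoxyiodo)benzene
Product: 11 methyl (2S,3S)-6-isopropoxy-2-[4-(pivaloyloxy)phenyl]-4-(triflyloxy)-2,3-dihydrobenzofuran-3-carboxylate, via methyl enol ether 10 (not isolated)
Conditions: PhI(OAc)2 (1.1 equiv), H2SO4 (cat.), HC(OMe)3, 0 °C to rt; aq. NaHCO3 work-up
Reagents that add atoms: 8 trimethyl orthoformate, COC(OC)OC
Why: Acid and the orthoformate convert ketone 7 into methyl enol ether 10, whose C3 attacks the trivalent iodine of PhI(OAc)2 on the face anti to the C2 aryl group; methanol adds to the C4 oxocarbenium ion, and the benzo-ring carbon C4a, antiperiplanar to the equatorial C3–I bond, shifts from C4 to C3 through a phenonium-like transition state with loss of iodobenzene, the resulting dimethoxycarbenium ion ending as the methyl ester. This is the known hypervalent-iodine (or thallium trinitrate) oxidative ring contraction of flavanones in trimethyl orthoformate to methyl trans-2-aryl-2,3-dihydrobenzofuran-3-carboxylates. The five-membered ring is not closed by a cyclisation but arises by this 1,2-aryl shift (C3–C3a forms as C4–C4a breaks), the only ring-forming event being the transient three-membered phenonium bridge (3-exo ipso attack). The new C3 stereocentre is set by the C2 aryl group: anti addition of iodine followed by migration with inversion gives the 2,3-trans (2S,3S) ester, which is also the thermodynamically preferred epimer. The step needs migration of C4a in preference to the C2 hydrogen or the 2-aryl group and needs C2 to stay untouched; the 7-isopropoxy group para to C4a makes the benzo ring the best migrating group, the 4'-pivalate makes the 2-aryl group a poor migrating group and a poor stabiliser of a C2 cation, the 5-triflate tempers the arene against iodination, and the medium is never basic, so ring opening to a chalcone cannot occur.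

Step 5
Reactants: 12 4-hydroxyphenylboronic acid; 4 pivaloyl chloride
Product: 13 4-(pivaloyloxy)phenylboronic acid
Conditions: PivCl (1.1 equiv), pyridine, CH2Cl2–THF, 0 °C; aqueous work-up
Reagents that add atoms: 4 pivaloyl chloride, CC(C)(C)C(=O)Cl
Why: Phenol O-acylation; mixed B–O acyl species formed on the boronic acid revert on aqueous work-up.

Step 6
Reactants: 14 5,7-dihydroxychromone; 15 2-bromopropane
Product: 16 5-hydroxy-7-isopropoxy-4H-chromen-4-one
Conditions: i-PrBr (1.2 equiv), K2CO3, DMF, 60 °C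
Reagents that add atoms: 15 2-bromopropane, CC(C)Br
Why: Williamson etherification selective for the more acidic, non-chelated 7-hydroxyl; the chromone has no stereocentre, so basic conditions are harmless here.

Step 7
Reactants: 16 5-hydroxy-7-isopropoxy-4H-chromen-4-one; 17 benzyl bromide
Product: 18 5-(benzyloxy)-7-isopropoxy-4H-chromen-4-one
Conditions: BnBr, K2CO3, DMF, 70 °C
Reagents that add atoms: 17 benzyl bromide, BrCc1ccccc1
Why: Williamson etherification of the chelated 5-hydroxyl under more forcing conditions, again without stereochemical risk on the achiral chromone; benzyl is chosen because it is the only group later removed by hydrogenolysis.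

Step 8
Reactants: 18 5-(benzyloxy)-7-isopropoxy-4H-chromen-4-one; 13 4-(pivaloyloxy)phenylboronic acid
Product: 19 4-[(2R)-5-(benzyloxy)-7-isopropoxy-4-oxochroman-2-yl]phenyl pivalate
Conditions: Pd(OCOCF3)2 (5 mol%), (S)-t-BuPyOx (6 mol%), NH4PF6, H2O (5 equiv), ClCH2CH2Cl, 60 °C
Reagents that add atoms: 13 4-(pivaloyloxy)phenylboronic acid, CC(C)(C)C(=O)Oc1ccc(B(O)O)cc1
Why: Palladium-catalysed enantioselective conjugate addition of an arylboronic acid to a chromone (Hayashi–Miyaura-type 1,4-addition with a cationic divalent palladium/pyridine-oxazoline catalyst): transmetalation, enantioface-selective insertion of the C2=C3 bond into the aryl–palladium bond under control of the tert-butyl oxazoline and protonation of the palladium enolate set C2 as R under non-basic conditions that do not open the flavanone.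

Step 9
Reactants: 19 4-[(2R)-5-(benzyloxy)-7-isopropoxy-4-oxochroman-2-yl]phenyl pivalate; 8 trimethyl orthoformate; 9 (diacetoxyiodo)benzene
Product: 21 methyl (2R,3R)-4-(benzyloxy)-6-isopropoxy-2-[4-(pivaloyloxy)phenyl]-2,3-dihydrobenzofuran-3-carboxylate, via methyl enol ether 20 (not isolated)
Conditions: PhI(OAc)2 (1.05 equiv), H2SO4 (cat.), HC(OMe)3, 0 °C to rt; aq. NaHCO3 work-up
Reagents that add atoms: 8 trimethyl orthoformate, COC(OC)OC
Why: Same hypervalent-iodine oxidative ring contraction as in step 4, applied to the enantiomeric series: iodane addition anti to the C2 aryl group and invertive C4-to-C3 shift of C4a give the (2R,3R)-trans ester, the two ortho oxygens and the para isopropoxy group making the benzo ring the migrating group while the 4'-pivalate holds the 2-aryl group back.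

Step 10
Reactants: 21 methyl (2R,3R)-4-(benzyloxy)-6-isopropoxy-2-[4-(pivaloyloxy)phenyl]-2,3-dihydrobenzofuran-3-carboxylate
Product: 22 (2R,3R)-4-(benzyloxy)-6-isopropoxy-2-[4-(pivaloyloxy)phenyl]-2,3-dihydrobenzofuran-3-carboxylic acid (ring B acid)
Conditions: LiI, EtOAc, reflux; then 1 M HCl
Reagents that add atoms: none
Why: Nucleophilic ester dealkylation (SN2 attack of iodide at the O-methyl carbon): it avoids hydroxide, so the aryl pivalate survives, C2 bears no acidic hydrogen, and any epimerisation at C3 is irrelevant because this centre is reset in the couplings.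

Step 11
Reactants: 23 5-bromobenzene-1,3-diol; 4 pivaloyl chloride
Product: 24 5-bromo-1,3-phenylene dipivalate
Conditions: PivCl (2.3 equiv), pyridine, CH2Cl2, 0 °C to rt
Reagents that add atoms: 4 pivaloyl chloride, CC(C)(C)C(=O)Cl
Why: Double phenol O-acylation; the pivalates make the bromide electron-poor for oxidative addition and are removed with the other esters at the end.

Step 12
Reactants: 22 ring B acid; 24 5-bromo-1,3-phenylene dipivalate
Product: 25 5-{(2R,3R)-4-(benzyloxy)-6-isopropoxy-2-[4-(pivaloyloxy)phenyl]-2,3-dihydrobenzofuran-3-yl}-1,3-phenylene dipivalate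
Conditions: Ir[dF(CF3)ppy]2(dtbbpy)PF6 (2 mol%), NiCl2·glyme (10 mol%), dtbbpy (15 mol%), Cs2CO3, DMA, blue LEDs, rt
Reagents that add atoms: 24 5-bromo-1,3-phenylene dipivalate, CC(C)(C)C(=O)Oc1cc(Br)cc(OC(=O)C(C)(C)C)c1
Why: Nickel/photoredox decarboxylative arylation: the caesium carboxylate is oxidised by the excited iridium photocatalyst, CO2 is lost, the benzylic C3 radical is captured by the aryl–nickel bromide complex and reductive elimination delivers the aryl group trans to the C2 aryl group (substrate control), the unhindered ester-bearing aryl bromide being an easy electrophile.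

Step 13
Reactants: 25 5-{(2R,3R)-4-(benzyloxy)-6-isopropoxy-2-[4-(pivaloyloxy)phenyl]-2,3-dihydrobenzofuran-3-yl}-1,3-phenylene dipivalate
Product: 26 5-{(2R,3R)-4-hydroxy-6-isopropoxy-2-[4-(pivaloyloxy)phenyl]-2,3-dihydrobenzofuran-3-yl}-1,3-phenylene dipivalate
Conditions: H2 (1 atm), 10% Pd/C, EtOAc, rt
Reagents that add atoms: none
Why: Hydrogenolysis of the aryl benzyl ether; no alkene, halide or triflate is present, and the cyclic benzylic C2–O bond, deactivated by the para-pivaloyloxy group, is cleaved far more slowly than an O-benzyl group.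

Step 14
Reactants: 26 5-{(2R,3R)-4-hydroxy-6-isopropoxy-2-[4-(pivaloyloxy)phenyl]-2,3-dihydrobenzofuran-3-yl}-1,3-phenylene dipivalate; 6 trifluoromethanesulfonic anhydride
Product: 27 5-{(2R,3R)-6-isopropoxy-2-[4-(pivaloyloxy)phenyl]-4-(triflyloxy)-2,3-dihydrobenzofuran-3-yl}-1,3-phenylene dipivalate (ring C triflate)
Conditions: Tf2O, pyridine, CH2Cl2, 0 °C
Reagents that add atoms: 6 trifluoromethanesulfonic anhydride, O=S(=O)(OS(=O)(=O)C(F)(F)F)C(F)(F)F
Why: Phenol O-triflation gives the aryl electrophile through which ring C is later joined to C3 of ring A.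

Step 15
Reactants: 11 methyl (2S,3S)-6-isopropoxy-2-[4-(pivaloyloxy)phenyl]-4-(triflyloxy)-2,3-dihydrobenzofuran-3-carboxylate; 22 ring B acid
Product: 28 methyl (2S,3S)-4-{(2R,3R)-4-(benzyloxy)-6-isopropoxy-2-[4-(pivaloyloxy)phenyl]-2,3-dihydrobenzofuran-3-yl}-6-isopropoxy-2-[4-(pivaloyloxy)phenyl]-2,3-dihydrobenzofuran-3-carboxylate (ring A–ring B ester)
Conditions: 22 (1.5 equiv), Ir[dF(CF3)ppy]2(dtbbpy)PF6 (2 mol%), NiBr2·glyme (10 mol%), dtbbpy (15 mol%), Cs2CO3, DMA, blue LEDs, rt
Reagents that add atoms: 22 ring B acid, CC(C)(C)C(=O)Oc1ccc([C@@H]2Oc3cc(OC(C)C)cc(OCc4ccccc4)c3[C@H]2C(=O)O)cc1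
Why: Same nickel/photoredox decarboxylative arylation, now with an aryl triflate as the electrophile (triflates enter the nickel/bipyridine cycle by oxidative addition as bromides do): the ring B C3 radical from 22 couples at C4 of ring A and the new C3 stereocentre of ring B is set trans to its own C2 aryl group, the methyl ester and all pivalates being inert.

Step 16
Reactants: 28 ring A–ring B ester
Product: 29 (2S,3S)-4-{(2R,3R)-4-(benzyloxy)-6-isopropoxy-2-[4-(pivaloyloxy)phenyl]-2,3-dihydrobenzofuran-3-yl}-6-isopropoxy-2-[4-(pivaloyloxy)phenyl]-2,3-dihydrobenzofuran-3-carboxylic acid (ring A–ring B acid)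
Conditions: LiI, EtOAc, reflux; then 1 M HCl
Reagents that add atoms: none
Why: Nucleophilic ester dealkylation by iodide at the O-methyl carbon, which is unaffected by the crowding around the acyl carbon and leaves the aryl pivalates, the benzyl ether and all four stereocentres alone.

Step 17
Reactants: 29 ring A–ring B acid; 27 ring C triflate
Product: 30 5-[(2R,3R)-4-{(2S,3S)-4-[(2R,3R)-4-(benzyloxy)-6-isopropoxy-2-(4-pivaloyloxyphenyl)-2,3-dihydrobenzofuran-3-yl]-6-isopropoxy-2-(4-pivaloyloxyphenyl)-2,3-dihydrobenzofuran-3-yl}-6-isopropoxy-2-(4-pivaloyloxyphenyl)-2,3-dihydrobenzofuran-3-yl]-1,3-phenylene dipivalate (ring A–B–C benzyl ether)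
Conditions: Ir[dF(CF3)ppy]2(dtbbpy)PF6 (2 mol%), NiBr2·glyme (10 mol%), dtbbpy (15 mol%), Cs2CO3, DMA, blue LEDs, rt
Reagents that add atoms: 27 ring C triflate, FC(F)(F)S(=O)(=O)Oc1cc(OC(C)C)cc2c1[C@@H](c1cc(OC(=O)C(C)(C)C)cc(OC(=O)C(C)(C)C)c1)[C@H](c1ccc(OC(=O)C(C)(C)C)cc1)O2
Why: Third use of the nickel/photoredox decarboxylative arylation: the C3 radical of ring A, formed from the carboxylate of 29, is captured by the aryl–nickel species derived from triflate 27 and reductive elimination on the less hindered face places ring C trans to the C2 aryl group of ring A, which fixes the last stereocentre as 3S.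

Step 18
Reactants: 30 ring A–B–C benzyl ether
Product: 31 ring A–B–C phenol (30 with 4-OH on ring B in place of 4-OBn)
Conditions: H2 (1 atm), 10% Pd/C, EtOAc, rt
Reagents that add atoms: none
Why: Hydrogenolysis of the single aryl benzyl ether; no alkene or triflate is present at this stage, and isopropyl ethers, pivalates and the deactivated cyclic benzylic ethers are not touched.

Step 19
Reactants: 31 ring A–B–C phenol; 6 trifluoromethanesulfonic anhydride
Product: 32 ring A–B–C triflate (4-OTf on ring B)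
Conditions: Tf2O, pyridine, CH2Cl2, 0 °C
Reagents that add atoms: 6 trifluoromethanesulfonic anhydride, O=S(=O)(OS(=O)(=O)C(F)(F)F)C(F)(F)F
Why: O-Triflation of the only free phenol installs the handle for the styryl group.

Step 20
Reactants: 32 ring A–B–C triflate; 33 3,4-diacetoxystyrene
Product: 34 ring A–B–C stilbene (ring B carrying 4-[(E)-2-(3,4-diacetoxyphenyl)ethenyl])
Conditions: Pd(OAc)2 (10 mol%), PPh3, LiCl, Et3N, DMF, 90 °C
Reagents that add atoms: 33 3,4-diacetoxystyrene, C=Cc1ccc(OC(C)=O)c(OC(C)=O)c1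
Why: Mizoroki–Heck reaction: oxidative addition of zerovalent palladium into the aryl triflate, chloride exchange (neutral pathway) for terminal-selective insertion of the styrene and syn β-hydride elimination give the E-stilbene, and aryl acetates and pivalates tolerate triethylamine in DMF.

Step 21
Reactants: 34 ring A–B–C stilbene
Product: 35 tris-phenol heptaester (34 with the three isopropyl ethers cleaved to 6-OH on rings A, B and C)
Conditions: BCl3, CH2Cl2, −78 to 0 °C; then MeOH/H2O
Reagents that add atoms: none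
Why: Lewis-acid dealkylation of aryl isopropyl ethers (the secondary alkyl group leaves as 2-chloropropane) at low temperature; the aryl esters and the E-alkene are inert, and the dihydrobenzofuran C2–O bonds resist ionisation because every 2-aryl group still carries its electron-withdrawing pivalate.

Step 22
Reactants: 35 tris-phenol heptaester
Product: 36 CNP0099535.1 (target)
Conditions: K2CO3, MeOH–THF (degassed, Ar), 0 °C to rt; then 1 M HCl to pH 5
Reagents that add atoms: none
Why: Base-mediated methanolysis (transesterification) of the five aryl pivalates and two aryl acetates under oxygen-free conditions; no stereocentre carries an acidic hydrogen, and the trans configuration of each dihydrobenzofuran is the thermodynamic one, so the six stereocentres are not at risk.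

Compound list
1 | (2S)-naringenin | O=C1C[C@@H](c2ccc(O)cc2)Oc2cc(O)cc(O)c12 | starting material
2 | propan-2-ol | CC(C)O | starting material
3 | (2S)-5-hydroxy-2-(4-hydroxyphenyl)-7-isopropoxychroman-4-one | O=C1C[C@@H](c2ccc(O)cc2)Oc2cc(OC(C)C)cc(O)c12 | intermediate
4 | pivaloyl chloride | CC(C)(C)C(=O)Cl | starting material
5 | 4-[(2S)-5-hydroxy-7-isopropoxy-4-oxochroman-2-yl]phenyl pivalate | O=C1C[C@@H](c2ccc(OC(=O)C(C)(C)C)cc2)Oc2cc(OC(C)C)cc(O)c12 | intermediate
6 | trifluoromethanesulfonic anhydride | O=S(=O)(OS(=O)(=O)C(F)(F)F)C(F)(F)F | starting material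
7 | 4-[(2S)-7-isopropoxy-4-oxo-5-(triflyloxy)chroman-2-yl]phenyl pivalate | O=C1C[C@@H](c2ccc(OC(=O)C(C)(C)C)cc2)Oc2cc(OC(C)C)cc(OS(=O)(=O)C(F)(F)F)c12 | intermediate
8 | trimethyl orthoformate | COC(OC)OC | starting material
9 | (diacetoxyiodo)benzene | CC(=O)OI(OC(C)=O)c1ccccc1 | starting material
10 | 4-[(2S)-7-isopropoxy-4-methoxy-5-(triflyloxy)-2H-chromen-2-yl]phenyl pivalate (methyl enol ether of 7) | COC1=C[C@@H](c2ccc(OC(=O)C(C)(C)C)cc2)Oc2cc(OC(C)C)cc(OS(=O)(=O)C(F)(F)F)c12 | intermediate
11 | methyl (2S,3S)-6-isopropoxy-2-[4-(pivaloyloxy)phenyl]-4-(triflyloxy)-2,3-dihydrobenzofuran-3-carboxylate | CC(C)(C)C(=O)Oc1ccc([C@H]2Oc3cc(OC(C)C)cc(OS(=O)(=O)C(F)(F)F)c3[C@@H]2C(=O)OC)cc1 | intermediate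
12 | 4-hydroxyphenylboronic acid | OB(O)c1ccc(O)cc1 | starting material
13 | 4-(pivaloyloxy)phenylboronic acid | CC(C)(C)C(=O)Oc1ccc(B(O)O)cc1 | intermediate
14 | 5,7-dihydroxychromone | O=c1ccoc2cc(O)cc(O)c12 | starting material
15 | 2-bromopropane | CC(C)Br | starting material
16 | 5-hydroxy-7-isopropoxy-4H-chromen-4-one | O=c1ccoc2cc(OC(C)C)cc(O)c12 | intermediate
17 | benzyl bromide | BrCc1ccccc1 | starting material
18 | 5-(benzyloxy)-7-isopropoxy-4H-chromen-4-one | O=c1ccoc2cc(OC(C)C)cc(OCc3ccccc3)c12 | intermediate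
19 | 4-[(2R)-5-(benzyloxy)-7-isopropoxy-4-oxochroman-2-yl]phenyl pivalate | O=C1C[C@H](c2ccc(OC(=O)C(C)(C)C)cc2)Oc2cc(OC(C)C)cc(OCc3ccccc3)c12 | intermediate
20 | 4-[(2R)-5-(benzyloxy)-7-isopropoxy-4-methoxy-2H-chromen-2-yl]phenyl pivalate (methyl enol ether of 19) | COC1=C[C@H](c2ccc(OC(=O)C(C)(C)C)cc2)Oc2cc(OC(C)C)cc(OCc3ccccc3)c12 | intermediate
21 | methyl (2R,3R)-4-(benzyloxy)-6-isopropoxy-2-[4-(pivaloyloxy)phenyl]-2,3-dihydrobenzofuran-3-carboxylate | CC(C)(C)C(=O)Oc1ccc([C@@H]2Oc3cc(OC(C)C)cc(OCc4ccccc4)c3[C@H]2C(=O)OC)cc1 | intermediate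
22 | (2R,3R)-4-(benzyloxy)-6-isopropoxy-2-[4-(pivaloyloxy)phenyl]-2,3-dihydrobenzofuran-3-carboxylic acid (ring B acid) | CC(C)(C)C(=O)Oc1ccc([C@@H]2Oc3cc(OC(C)C)cc(OCc4ccccc4)c3[C@H]2C(=O)O)cc1 | intermediate
23 | 5-bromobenzene-1,3-diol | Oc1cc(O)cc(Br)c1 | starting material
24 | 5-bromo-1,3-phenylene dipivalate | CC(C)(C)C(=O)Oc1cc(Br)cc(OC(=O)C(C)(C)C)c1 | intermediate
25 | 5-{(2R,3R)-4-(benzyloxy)-6-isopropoxy-2-[4-(pivaloyloxy)phenyl]-2,3-dihydrobenzofuran-3-yl}-1,3-phenylene dipivalate | c1ccccc1COc1cc(OC(C)C)cc2c1[C@@H](c1cc(OC(=O)C(C)(C)C)cc(OC(=O)C(C)(C)C)c1)[C@H](c1ccc(OC(=O)C(C)(C)C)cc1)O2 | intermediate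
26 | 5-{(2R,3R)-4-hydroxy-6-isopropoxy-2-[4-(pivaloyloxy)phenyl]-2,3-dihydrobenzofuran-3-yl}-1,3-phenylene dipivalate | Oc1cc(OC(C)C)cc2c1[C@@H](c1cc(OC(=O)C(C)(C)C)cc(OC(=O)C(C)(C)C)c1)[C@H](c1ccc(OC(=O)C(C)(C)C)cc1)O2 | intermediate
27 | 5-{(2R,3R)-6-isopropoxy-2-[4-(pivaloyloxy)phenyl]-4-(triflyloxy)-2,3-dihydrobenzofuran-3-yl}-1,3-phenylene dipivalate (ring C triflate) | FC(F)(F)S(=O)(=O)Oc1cc(OC(C)C)cc2c1[C@@H](c1cc(OC(=O)C(C)(C)C)cc(OC(=O)C(C)(C)C)c1)[C@H](c1ccc(OC(=O)C(C)(C)C)cc1)O2 | intermediate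
28 | ring A–ring B ester: methyl (2S,3S)-4-{(2R,3R)-4-(benzyloxy)-6-isopropoxy-2-[4-(pivaloyloxy)phenyl]-2,3-dihydrobenzofuran-3-yl}-6-isopropoxy-2-[4-(pivaloyloxy)phenyl]-2,3-dihydrobenzofuran-3-carboxylate | CC(C)(C)C(=O)Oc1ccc([C@H]2Oc3cc(OC(C)C)cc([C@@H]4c5c(OCc6ccccc6)cc(OC(C)C)cc5O[C@H]4c4ccc(OC(=O)C(C)(C)C)cc4)c3[C@@H]2C(=O)OC)cc1 | intermediate
29 | ring A–ring B acid (carboxylic acid of 28) | CC(C)(C)C(=O)Oc1ccc([C@H]2Oc3cc(OC(C)C)cc([C@@H]4c5c(OCc6ccccc6)cc(OC(C)C)cc5O[C@H]4c4ccc(OC(=O)C(C)(C)C)cc4)c3[C@@H]2C(=O)O)cc1 | intermediate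
30 | ring A–B–C benzyl ether: ring A (2S,3S) with the (2R,3R) ring C unit at C3 (through C4 of ring C) and the (2R,3R) 4-benzyloxy ring B unit at C4 (through C3 of ring B); 6-O-isopropyl on each ring, pivalates on all 4-hydroxyphenyl and resorcinol oxygens | CC(C)(C)C(=O)Oc1ccc([C@H]2Oc3cc(OC(C)C)cc([C@@H]4c5c(OCc6ccccc6)cc(OC(C)C)cc5O[C@H]4c4ccc(OC(=O)C(C)(C)C)cc4)c3[C@@H]2c2cc(OC(C)C)cc3c2[C@@H](c2cc(OC(=O)C(C)(C)C)cc(OC(=O)C(C)(C)C)c2)[C@H](c2ccc(OC(=O)C(C)(C)C)cc2)O3)cc1 | intermediate
31 | ring A–B–C phenol (30 with 4-OH on ring B) | CC(C)(C)C(=O)Oc1ccc([C@H]2Oc3cc(OC(C)C)cc([C@@H]4c5c(O)cc(OC(C)C)cc5O[C@H]4c4ccc(OC(=O)C(C)(C)C)cc4)c3[C@@H]2c2cc(OC(C)C)cc3c2[C@@H](c2cc(OC(=O)C(C)(C)C)cc(OC(=O)C(C)(C)C)c2)[C@H](c2ccc(OC(=O)C(C)(C)C)cc2)O3)cc1 | intermediate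
32 | ring A–B–C triflate (4-OTf on ring B) | CC(C)(C)C(=O)Oc1ccc([C@H]2Oc3cc(OC(C)C)cc([C@@H]4c5c(OS(=O)(=O)C(F)(F)F)cc(OC(C)C)cc5O[C@H]4c4ccc(OC(=O)C(C)(C)C)cc4)c3[C@@H]2c2cc(OC(C)C)cc3c2[C@@H](c2cc(OC(=O)C(C)(C)C)cc(OC(=O)C(C)(C)C)c2)[C@H](c2ccc(OC(=O)C(C)(C)C)cc2)O3)cc1 | intermediate
33 | 3,4-diacetoxystyrene (4-vinyl-1,2-phenylene diacetate) | C=Cc1ccc(OC(C)=O)c(OC(C)=O)c1 | starting material
34 | ring A–B–C stilbene (ring B carrying 4-[(E)-2-(3,4-diacetoxyphenyl)ethenyl]) | CC(C)(C)C(=O)Oc1ccc([C@H]2Oc3cc(OC(C)C)cc([C@@H]4c5c(/C=C/c6ccc(OC(C)=O)c(OC(C)=O)c6)cc(OC(C)C)cc5O[C@H]4c4ccc(OC(=O)C(C)(C)C)cc4)c3[C@@H]2c2cc(OC(C)C)cc3c2[C@@H](c2cc(OC(=O)C(C)(C)C)cc(OC(=O)C(C)(C)C)c2)[C@H](c2ccc(OC(=O)C(C)(C)C)cc2)O3)cc1 | intermediate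
35 | tris-phenol heptaester (34 with 6-OH on rings A, B and C) | CC(C)(C)C(=O)Oc1ccc([C@H]2Oc3cc(O)cc([C@@H]4c5c(/C=C/c6ccc(OC(C)=O)c(OC(C)=O)c6)cc(O)cc5O[C@H]4c4ccc(OC(=O)C(C)(C)C)cc4)c3[C@@H]2c2cc(O)cc3c2[C@@H](c2cc(OC(=O)C(C)(C)C)cc(OC(=O)C(C)(C)C)c2)[C@H](c2ccc(OC(=O)C(C)(C)C)cc2)O3)cc1 | intermediate
36 | CNP0099535.1: ring A (2S,3S), ring B (2R,3R), ring C (2R,3R), E-alkene | Oc1ccc([C@H]2Oc3cc(O)cc([C@@H]4c5c(/C=C/c6ccc(O)c(O)c6)cc(O)cc5O[C@H]4c4ccc(O)cc4)c3[C@@H]2c2cc(O)cc3c2[C@@H](c2cc(O)cc(O)c2)[C@H](c2ccc(O)cc2)O3)cc1 | target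

Total step count: 22. Longest linear sequence: 14 steps (steps 6, 7, 8, 9, 10, 12, 13, 14, 17, 18, 19, 20, 21, 22).

Steps most likely to fail

Step 17. Oxidative addition of nickel into the ortho-substituted triflate 27 may be slow, and capture of the C3 radical of ring A, flanked by the C2 aryl group and by ring B at C4, may be slower still, so that protodecarboxylation, oxidation of the radical with aromatisation to a benzofuran, or erosion of the trans selectivity could take over. The fallback sets out from 29 and 27 and returns at 30 by a thermal reductive cross-electrophile coupling instead of the photoredox union. Acid 29 would be condensed with N-hydroxyphthalimide (DIC, cat. DMAP, CH2Cl2) to the N-acyloxyphthalimide ester F1. Triflate 27 would be exchanged with NaI under [Cp*Ru(MeCN)3]OTf catalysis (DMI, 100 °C) to the ring C aryl iodide F2. F1 and F2 would then be joined with NiBr2·glyme, dtbbpy and zinc dust in DMA at rt: single-electron reduction of the ester releases the same C3 radical, and the same substrate control should give 30.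

Step 15. The triflate of 11 may be reduced or hydrolysed faster than it couples, and the ring B radical may dimerise or be reduced, because carbon–carbon bond formation between two ortho-flanked partners is slow. The fallback sets out from 11 and 22 and returns at 28 by inverting the role of ring A from electrophile to nucleophile. Triflate 11 would be borylated with B2(OH)4 (Pd(OAc)2, XPhos, KOAc, EtOH, 80 °C) to the arylboronic acid F3. Acid 22 would be converted with N-hydroxytetrachlorophthalimide and DIC into the redox-active ester F4. A nickel-catalysed decarboxylative Suzuki–Miyaura-type arylation of F4 with F3 (NiCl2·6H2O, 4,7-diphenyl-1,10-phenanthroline, Et3N, dioxane–DMF, 75 °C) would then give 28, the ring B C3 centre again being set trans to its C2 aryl group.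

Step 4. The aryl shift may lose out to elimination across C2–C3 (flavone formation) or to migration of the 2-aryl group, the arene may be iodinated or over-oxidised, or acid may erode the C2 configuration.

Further compounds
F1 | step 17 | 1,3-dioxoisoindolin-2-yl ester of ring A–ring B acid 29 | CC(C)(C)C(=O)Oc1ccc([C@H]2Oc3cc(OC(C)C)cc([C@@H]4c5c(OCc6ccccc6)cc(OC(C)C)cc5O[C@H]4c4ccc(OC(=O)C(C)(C)C)cc4)c3[C@@H]2C(=O)ON2C(=O)c3ccccc3C2=O)cc1
F2 | step 17 | 5-{(2R,3R)-4-iodo-6-isopropoxy-2-[4-(pivaloyloxy)phenyl]-2,3-dihydrobenzofuran-3-yl}-1,3-phenylene dipivalate | Ic1cc(OC(C)C)cc2c1[C@@H](c1cc(OC(=O)C(C)(C)C)cc(OC(=O)C(C)(C)C)c1)[C@H](c1ccc(OC(=O)C(C)(C)C)cc1)O2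
F3 | step 15 | {(2S,3S)-6-isopropoxy-3-(methoxycarbonyl)-2-[4-(pivaloyloxy)phenyl]-2,3-dihydrobenzofuran-4-yl}boronic acid | CC(C)(C)C(=O)Oc1ccc([C@H]2Oc3cc(OC(C)C)cc(B(O)O)c3[C@@H]2C(=O)OC)cc1
F4 | step 15 | 4,5,6,7-tetrachloro-1,3-dioxoisoindolin-2-yl ester of ring B acid 22 | CC(C)(C)C(=O)Oc1ccc([C@@H]2Oc3cc(OC(C)C)cc(OCc4ccccc4)c3[C@H]2C(=O)ON2C(=O)c3c(Cl)c(Cl)c(Cl)c(Cl)c3C2=O)cc1
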